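## Retrosynthetic overview

1. The target comes from its tetra-MOM ether by global acetal cleavage (last step).
2. C2–C1′ disconnection: Rh/chiral-diene enantioselective conjugate arylation of a 6-geranyl-3,5,7-tris(MOMO)chromone with a 4-methoxy-3-(MOMO)phenylboronic acid. This attaches the B-ring and sets both stereocentres.
3. C-ring (pyranone) is closed onto the finished A-ring: an o-hydroxyaryl MOMO-methyl ketone plus DMF-DMA. The ketone comes from directed ortho-lithiation of an aryl THP ether and a glycolate Weinreb amide.
4. A-ring is resorcinol throughout. O1 is installed by Ir-catalysed C–H borylation/oxidation. The aryl–geranyl bond comes from Ni-catalysed coupling of a 2,6-bis(MOMO)benzyl chloride with the (E)-alkenylalane made by Zr-catalysed methylalumination of 6-methylhept-5-en-1-yne.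
5. Ring order: A (resorcinol, side chain attached) → C (chromone) → B (anisole-derived, preformed) attached last.

Assumption: the chiral diene delivers aryl to chromone C2 with the same facial sense it shows for cyclic enones; if the sense is reversed on this substrate, the ligand antipode is used.

## Route

**Step 1**
Reactants: 1 resorcinol
Product: 2 1,3-bis(methoxymethoxy)benzene
Conditions: NaH, MOMCl, DMF, 0 °C → rt
Reagents that add atoms: chloromethyl methyl ether, COCCl
Why: Williamson-type O-alkylation (MOM protection) of both phenols, giving two ortho-directing groups.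

**Step 2**
Reactants: 2 1,3-bis(methoxymethoxy)benzene
Product: 3 [2,6-bis(methoxymethoxy)phenyl]methanol
Conditions: n-BuLi, THF, 0 °C, 1 h; dry (CH2O)n, −78 °C → rt
Reagents that add atoms: paraformaldehyde (as formaldehyde), C=O
Why: Directed ortho-metalation at the doubly activated C2 between the two OMOM groups, then hydroxymethylation of the aryllithium.

**Step 3**
Reactants: 3 [2,6-bis(methoxymethoxy)phenyl]methanol
Product: 4 2-(chloromethyl)-1,3-bis(methoxymethoxy)benzene
Conditions: MsCl, Et3N, CH2Cl2, −10 °C; LiCl, THF, rt; used crude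
Reagents that add atoms: lithium chloride, [Li+].[Cl-] (MsCl is only the activator)
Why: Mesylation followed by SN2 chloride displacement under non-acidic conditions keeps the MOM ethers intact.

**Step 4**
Reactants: 5 5-bromo-2-methylpent-2-ene; 6 lithium acetylide–ethylenediamine complex
Product: 7 6-methylhept-5-en-1-yne
Conditions: DMSO, 10 °C → rt; pentane extraction, distillation
Reagents that add atoms: none (both carbon sources are numbered reactants)
Why: SN2 alkylation of acetylide by the primary homoallylic bromide gives the terminal enyne.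

**Step 5**
Reactants: 4 2-(chloromethyl)-1,3-bis(methoxymethoxy)benzene; 7 6-methylhept-5-en-1-yne
Product: 8 2-[(2E)-3,7-dimethylocta-2,6-dien-1-yl]-1,3-bis(methoxymethoxy)benzene
Conditions: 7, Me3Al, Cp2ZrCl2 (25 mol%), ClCH2CH2Cl, rt; volatiles removed; THF; 4, Ni(PPh3)4 (3 mol%, from NiCl2(PPh3)2/2 n-BuLi), rt; Rochelle-salt work-up
Reagents that add atoms: trimethylaluminium, C[Al](C)C (supplies the C3″ methyl)
Why: Negishi Zr-catalysed syn-methylalumination gives the (E)-2-methylalkenylalane, and Ni(0)-catalysed alkenylalane–benzyl chloride cross-coupling proceeds with retention, so the 2″E olefin is fixed (the same coupling type is used on polyalkoxybenzyl chlorides in ubiquinone syntheses).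

**Step 6**
Reactants: 8 2-geranyl-1,3-bis(methoxymethoxy)benzene
Product: 9 4-[(2E)-3,7-dimethylocta-2,6-dien-1-yl]-3,5-bis(methoxymethoxy)phenol
Conditions: [Ir(OMe)(cod)]2 (1.5 mol%), dtbpy (3 mol%), B2pin2, THF, 70 °C; then aq. H2O2, NaOH, 0 °C
Reagents that add atoms: hydrogen peroxide, OO (phenolic oxygen); B2pin2 is transient
Why: Sterically controlled Ir-catalysed aromatic C–H borylation hits the only C–H with no ortho substituent (C5), and alkaline peroxide oxidation of the ArBpin gives the phenol without touching the trisubstituted olefins.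

**Step 7**
Reactants: 9 4-geranyl-3,5-bis(methoxymethoxy)phenol
Product: 10 2-{4-[(2E)-3,7-dimethylocta-2,6-dien-1-yl]-3,5-bis(methoxymethoxy)phenoxy}tetrahydro-2H-pyran (racemic at the acetal carbon)
Conditions: 3,4-dihydro-2H-pyran, PPTS (10 mol%), CH2Cl2, rt
Reagents that add atoms: 3,4-dihydro-2H-pyran, C1=COCCC1
Why: Acid-catalysed acetalisation gives a THP ether that directs ortho-lithiation and can later be removed in the presence of MOM ethers.

**Step 8**
Reactants: 11 methyl glycolate
Product: 12 methyl 2-(methoxymethoxy)acetate
Conditions: MOMCl, i-Pr2NEt, CH2Cl2, 0 °C → rt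
Reagents that add atoms: chloromethyl methyl ether, COCCl
Why: Standard MOM protection of a primary alcohol.

**Step 9**
Reactants: 12 methyl 2-(methoxymethoxy)acetate
Product: 13 N-methoxy-2-(methoxymethoxy)-N-methylacetamide
Conditions: MeNH(OMe)·HCl, i-PrMgCl, THF, −20 °C
Reagents that add atoms: N,O-dimethylhydroxylamine hydrochloride, CNOC.Cl
Why: Magnesium-amide aminolysis of the ester gives the Weinreb amide.

**Step 10**
Reactants: 10 aryl THP ether; 13 Weinreb amide
Product: 14 1-{3-[(2E)-3,7-dimethylocta-2,6-dien-1-yl]-2,4-bis(methoxymethoxy)-6-(tetrahydro-2H-pyran-2-yloxy)phenyl}-2-(methoxymethoxy)ethan-1-one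
Conditions: n-BuLi, TMEDA, THF, −20 → 0 °C; 13, −78 → 0 °C; aq. NH4Cl
Reagents that add atoms: none (13 is a numbered reactant)
Why: Directed ortho-metalation at the only remaining ring C–H type (flanked by OTHP and OMOM; the two sites are equivalent), then Weinreb ketone synthesis, whose stable chelate prevents over-addition.

**Step 11**
Reactants: 14 THP-protected ketone
Product: 15 1-{3-[(2E)-3,7-dimethylocta-2,6-dien-1-yl]-6-hydroxy-2,4-bis(methoxymethoxy)phenyl}-2-(methoxymethoxy)ethan-1-one
Conditions: PPTS (20 mol%), MeOH, 40 °C
Reagents that add atoms: none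
Why: Selective acetal methanolysis, since the aryl THP ether cleaves far faster than MOM ethers under PPTS; this frees only the oxygen that becomes O1 and so fixes the 6- (not 8-) geranyl regiochemistry.

**Step 12**
Reactants: 15 o-hydroxyaryl ketone
Product: 16 6-[(2E)-3,7-dimethylocta-2,6-dien-1-yl]-3,5,7-tris(methoxymethoxy)-4H-chromen-4-one
Conditions: DMF-DMA, toluene, 90 °C; then PPTS (cat.), toluene, 70 °C
Reagents that add atoms: N,N-dimethylformamide dimethyl acetal, COC(OC)N(C)C (supplies C2)
Why: Enaminone formation at the only enolisable CH2, then intramolecular addition–elimination of the phenol with loss of Me2NH (the enaminone chromone synthesis, as used for isoflavones from deoxybenzoins) closes the C-ring.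

**Step 13**
Reactants: 17 anisole
Product: 18 2-methoxyphenol
Conditions: n-BuLi, TMEDA, Et2O, 0 °C → rt; B(OMe)3, −78 °C; H2O2, AcOH, 0 °C
Reagents that add atoms: hydrogen peroxide, OO (B(OMe)3 is transient)
Why: Directed ortho-metalation of anisole, borylation and boronate oxidation install the ortho oxygen.

**Step 14**
Reactants: 18 2-methoxyphenol
Product: 19 2-methoxyphenyl acetate
Conditions: Ac2O, pyridine, DMAP (cat.), rt
Reagents that add atoms: acetic anhydride, CC(=O)OC(C)=O
Why: O-acetylation attenuates the phenol oxygen so the OMe group controls the next substitution.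

**Step 15**
Reactants: 19 2-methoxyphenyl acetate
Product: 20 5-bromo-2-methoxyphenyl acetate
Conditions: NBS, MeCN, rt
Reagents that add atoms: N-bromosuccinimide, O=C1CCC(=O)N1Br
Why: Electrophilic aromatic bromination para to the stronger donor (OMe), not para to OAc.

**Step 16**
Reactants: 20 5-bromo-2-methoxyphenyl acetate
Product: 21 5-bromo-2-methoxyphenol
Conditions: K2CO3, MeOH, rt
Reagents that add atoms: none
Why: Mild methanolysis of the aryl acetate.

**Step 17**
Reactants: 21 5-bromo-2-methoxyphenol
Product: 22 4-bromo-1-methoxy-2-(methoxymethoxy)benzene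
Conditions: MOMCl, i-Pr2NEt, CH2Cl2, 0 °C → rt
Reagents that add atoms: chloromethyl methyl ether, COCCl
Why: MOM protection gives a base-stable group that is removed with the others in the last step.

**Step 18**
Reactants: 22 4-bromo-1-methoxy-2-(methoxymethoxy)benzene
Product: 23 [4-methoxy-3-(methoxymethoxy)phenyl]boronic acid
Conditions: n-BuLi, THF, −78 °C; B(Oi-Pr)3; aq. NH4Cl
Reagents that add atoms: triisopropyl borate, CC(C)OB(OC(C)C)OC(C)C; water, O
Why: Br–Li exchange at −78 °C is faster than any ortho-lithiation, and the aryllithium is trapped as the borate and hydrolysed to the boronic acid.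

**Step 19**
Reactants: 16 3,5,7-tris(MOMO)-6-geranylchromone; 23 arylboronic acid
Product: 24 (2R,3R)-6-[(2E)-3,7-dimethylocta-2,6-dien-1-yl]-2-[4-methoxy-3-(methoxymethoxy)phenyl]-3,5,7-tris(methoxymethoxy)-2,3-dihydro-4H-chromen-4-one
Conditions: [RhCl(C2H4)2]2 (2.5 mol%), (S,S)-Ph-bod* [(1S,4S)-2,5-diphenylbicyclo[2.2.2]octa-2,5-diene] (5.5 mol%), KOH (10 mol%), 23 (2.5 equiv), 1,4-dioxane/H2O 10:1, 40 °C; then DBU (10 mol%), CH2Cl2, 0 °C if any cis C3-epimer remains
Reagents that add atoms: none (C3–H comes from water)
Why: Proposed new method: Rh(I)/chiral-diene 1,4-arylation of a 3-alkoxychromone — Ar–Rh(diene*) from B→Rh transmetalation inserts C2=C3 with aryl delivered to C2 on the face chosen by the C2-symmetric diene (sets 2R), water hydrolyses the C3-OMOM oxa-π-allyl rhodium back to Rh–OH, and C3 is set by protonation followed by enolisation-based equilibration to the diequatorial 2,3-trans isomer (3R; E1cB ring opening is slow because the endocyclic C2–O1 bond is poorly aligned with the enolate π system); the closest known reaction type is the Rh/diene (Hayashi–Miyaura) or Pd/PyOx asymmetric conjugate arylation of 3-unsubstituted chromones to flavanones, which has not been shown for 3-oxygenated chromones or used to make dihydroflavonols directly.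

**Step 20**
Reactants: 24 tetra-MOM dihydroflavonol
Product: 25 4′-O-methyldiplacol, (2R,3R)-6-[(2E)-3,7-dimethylocta-2,6-dien-1-yl]-3,5,7-trihydroxy-2-(3-hydroxy-4-methoxyphenyl)-2,3-dihydro-4H-chromen-4-one
Conditions: 3 M aq. HCl/MeOH (1:4), 45 °C, monitored and stopped at full conversion
Reagents that add atoms: none
Why: Acid-catalysed acetal hydrolysis removes all four MOM groups; the trans-dihydroflavonol is configurationally stable in acid (4′-OMe blocks quinone-methide epimerisation), and the short, mild exposure limits acid cyclisation of the geranyl chain onto the flanking phenols.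

## Compound list

1 | resorcinol | Oc1cccc(O)c1 | starting material
2 | 1,3-bis(methoxymethoxy)benzene | COCOc1cccc(OCOC)c1 | intermediate
3 | [2,6-bis(methoxymethoxy)phenyl]methanol | COCOc1cccc(OCOC)c1CO | intermediate
4 | 2-(chloromethyl)-1,3-bis(methoxymethoxy)benzene | COCOc1cccc(OCOC)c1CCl | intermediate
5 | 5-bromo-2-methylpent-2-ene | CC(C)=CCCBr | starting material
6 | lithium acetylide–ethylenediamine complex | [Li]C#C.NCCN | starting material
7 | 6-methylhept-5-en-1-yne | C#CCCC=C(C)C | intermediate
8 | 2-[(2E)-3,7-dimethylocta-2,6-dien-1-yl]-1,3-bis(methoxymethoxy)benzene | COCOc1cccc(OCOC)c1C/C=C(\C)CCC=C(C)C | intermediate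
9 | 4-[(2E)-3,7-dimethylocta-2,6-dien-1-yl]-3,5-bis(methoxymethoxy)phenol | COCOc1cc(O)cc(OCOC)c1C/C=C(\C)CCC=C(C)C | intermediate
10 | 2-{4-geranyl-3,5-bis(methoxymethoxy)phenoxy}tetrahydro-2H-pyran (racemic acetal) | COCOc1cc(OC2CCCCO2)cc(OCOC)c1C/C=C(\C)CCC=C(C)C | intermediate
11 | methyl glycolate | COC(=O)CO | starting material
12 | methyl 2-(methoxymethoxy)acetate | COCOCC(=O)OC | intermediate
13 | N-methoxy-2-(methoxymethoxy)-N-methylacetamide | COCOCC(=O)N(C)OC | intermediate
14 | 1-{3-geranyl-2,4-bis(methoxymethoxy)-6-(tetrahydro-2H-pyran-2-yloxy)phenyl}-2-(methoxymethoxy)ethan-1-one (racemic acetal) | COCOCC(=O)c1c(OC2CCCCO2)cc(OCOC)c(C/C=C(\C)CCC=C(C)C)c1OCOC | intermediate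
15 | 1-{3-geranyl-6-hydroxy-2,4-bis(methoxymethoxy)phenyl}-2-(methoxymethoxy)ethan-1-one | COCOCC(=O)c1c(O)cc(OCOC)c(C/C=C(\C)CCC=C(C)C)c1OCOC | intermediate
16 | 6-geranyl-3,5,7-tris(methoxymethoxy)-4H-chromen-4-one | COCOC1=COc2cc(OCOC)c(C/C=C(\C)CCC=C(C)C)c(OCOC)c2C1=O | intermediate
17 | anisole | COc1ccccc1 | starting material
18 | 2-methoxyphenol | COc1ccccc1O | intermediate
19 | 2-methoxyphenyl acetate | COc1ccccc1OC(C)=O | intermediate
20 | 5-bromo-2-methoxyphenyl acetate | COc1ccc(Br)cc1OC(C)=O | intermediate
21 | 5-bromo-2-methoxyphenol | COc1ccc(Br)cc1O | intermediate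
22 | 4-bromo-1-methoxy-2-(methoxymethoxy)benzene | COCOc1cc(Br)ccc1OC | intermediate
23 | [4-methoxy-3-(methoxymethoxy)phenyl]boronic acid | COCOc1cc(B(O)O)ccc1OC | intermediate
24 | (2R,3R)-6-geranyl-2-[4-methoxy-3-(methoxymethoxy)phenyl]-3,5,7-tris(methoxymethoxy)chroman-4-one | COCOc1cc([C@H]2Oc3cc(OCOC)c(C/C=C(\C)CCC=C(C)C)c(OCOC)c3C(=O)[C@@H]2OCOC)ccc1OC | intermediate
25 | 4′-O-methyldiplacol | COc1ccc([C@H]2Oc3cc(O)c(C/C=C(\C)CCC=C(C)C)c(O)c3C(=O)[C@@H]2O)cc1O | target

## Summary

Total step count: 20.
Longest linear sequence: 11 steps (steps 1, 2, 3, 5, 6, 7, 10, 11, 12, 19, 20, from resorcinol).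

Three steps most likely to fail:

1. **Step 19 (proposed new Rh arylation of the 3-alkoxychromone).** Risks are sluggish insertion into the α-oxygenated, electron-rich enone, incomplete C3 control, or ring opening. Fallback with known chemistry: use N-methoxy-N-methylacetamide in step 10 to reach the 3-unsubstituted chromone, run the established Rh/diene asymmetric 1,4-arylation of that chromone with 23 to the (2S)-flavanone, then introduce the 3-OH by enolate hydroxylation (KHMDS, −78 °C; Davis N-sulfonyloxaziridine) anti to the 2-aryl group. This gives the same (2R,3R)-trans compound without an olefin-reactive oxidant.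

2. **Step 5 (Ni-catalysed alkenylalane/benzyl chloride coupling).** Risks are the labile electron-rich benzyl chloride and Lewis-acidic alane near MOM ethers. Fallback: reverse the polarity. Convert 7 to geraniol (the same Zr-catalysed methylalumination, quenched with paraformaldehyde) and then geranyl bromide (PBr3), and alkylate the aryl-copper made from lithiated 2 (n-BuLi, CuI). This gives 8 directly with no benzyl chloride.

3. **Step 6 (Ir C–H borylation with the geranyl olefins present).** Risks are olefin hydroboration or isomerisation. Fallback: change the order. Borylate/oxidise 2 itself to 3,5-bis(methoxymethoxy)phenol, protect it as the TIPS ether (which blocks its flanking positions), lithiate between the two OMOM groups and introduce the geranyl unit by the aryl-copper/geranyl bromide alkylation above, then remove TIPS with TBAF to rejoin the route at 9.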